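The furofuran is cut at the C8–C9 bond (lignan numbering: C7–C9 on the guaiacyl side, C7'–C9' on the prenyloxyaryl side). Ring A (C7–O–C9'–C8'–C8) is built first as a 5-aryl-2,3-dihydrofuran. This exploits the fact that C7 is both benzylic and bonded to the ring A oxygen: as an enol ether carbon it makes C8 a radical acceptor and stabilises the radical left at C7. One tin hydride operation then forms C8–C9, closes ring B (C7'–O–C9–C8–C8') and sets C8 and C7. The precursor carries an O–CH2–SePh group on the C7' oxygen; its C7' and C8' centres come from an Evans syn aldol.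

Key step: step 11

Remark: the target is read as the (1S,3aS,4R,6aS) isomer, with the guaiacyl ring endo at C7 and the prenyloxyaryl ring exo at C7'; this requires the (R)-benzyl auxiliary in the aldol.

Abbreviations: prenyl = 3-methylbut-2-en-1-yl; TBS = tert-butyldimethylsilyl; THP = oxan-2-yl (tetrahydropyran-2-yl); ArP = 3-methoxy-4-(prenyloxy)phenyl; ArG = 4-(TBS-oxy)-3-methoxyphenyl.

Step 1
Reactants: 1 vanillin; 2 prenyl bromide
Product: 3 O-prenylvanillin (3-methoxy-4-(prenyloxy)benzaldehyde)
Conditions: K2CO3, DMF, rt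
Reagents that add atoms: none
Why: Williamson ether synthesis, in which the phenoxide of 1 displaces bromide from the primary allylic halide 2 by SN2 and no stereocentre is formed.

Step 2
Reactants: 4 (R)-4-benzyl-1,3-oxazolidin-2-one; 5 methyl 4-chloro-4-oxobutanoate
Product: 6 methyl 4-[(4R)-4-benzyl-2-oxo-1,3-oxazolidin-3-yl]-4-oxobutanoate
Conditions: Et3N, DMAP (cat.), CH2Cl2, 0 °C → rt
Reagents that add atoms: none
Why: DMAP-catalysed N-acylation of the oxazolidinone by the acid chloride (nucleophilic acyl substitution) leaves the methyl ester untouched, and the only stereocentre is the one brought in by 4.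

Step 3
Reactants: 6 succinate imide; 3 O-prenylvanillin
Product: 9 trans lactone imide (4R)-4-benzyl-3-{[(2R,3R)-2-ArP-5-oxooxolan-3-yl]carbonyl}-1,3-oxazolidin-2-one, via boron enolate 7 (not isolated), via syn-aldol adduct 8 (not isolated)
Conditions: Bu2BOTf, iPr2NEt, CH2Cl2, −78 → 0 °C; then 3, −78 → 0 °C; pH 7 buffer, MeOH, H2O2, 0 °C; then PPTS (cat.), CH2Cl2, rt
Reagents that add atoms: none
Why: Evans syn-aldol, in which soft enolisation gives the Z boron enolate 7 that adds to 3 through a Zimmerman–Traxler chair on the face away from the benzyl group of the (R)-auxiliary, setting C8' and C7' as the 2R,3R syn pair of 8, whose C7' hydroxyl then closes on the methyl ester (lactonisation with loss of methanol) to give the lactone with aryl and acyl groups trans.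

Step 4
Reactants: 9 trans lactone imide
Product: 10 (4S,5R)-4-(hydroxymethyl)-5-ArP-oxolan-2-one
Conditions: NaBH4, THF–H2O (4:1), 0 °C
Reagents that add atoms: none
Why: Reductive cleavage of the N-acyl oxazolidinone by borohydride (hydride attack at the more electrophilic exocyclic imide carbonyl, then reduction of the released aldehyde) should turn C9' into CH2OH and return the auxiliary, while the γ-lactone and the prenyl alkene are inert at 0 °C and C7' and C8' are not touched.

Step 5
Reactants: 10 hydroxymethyl lactone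
Product: 11 (4S,5R)-5-ArP-4-[(THP-oxy)methyl]oxolan-2-one (both epimers at the acetal carbon)
Conditions: 3,4-dihydro-2H-pyran, PPTS (cat.), CH2Cl2, rt
Reagents that add atoms: 3,4-dihydro-2H-pyran, C1=COCCC1
Why: Acid-catalysed addition of the primary alcohol to the enol ether (tetrahydropyranyl acetal formation) masks the C9' oxygen with a group that, unlike a silyl ether, cannot migrate to the neighbouring C7' alkoxide of step 7 and that leaves under mild acid, the new acetal centre being formed as both epimers without consequence.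

Step 6
Reactants: 11 THP-protected lactone
Product: 12 (3S,4R)-4-hydroxy-N-methoxy-N-methyl-4-ArP-3-[(THP-oxy)methyl]butanamide
Conditions: MeNH(OMe)·HCl, iPrMgCl, THF, −20 °C; then 11, −20 → 0 °C; aq NH4Cl
Reagents that add atoms: N,O-dimethylhydroxylamine hydrochloride, CNOC.Cl
Why: Weinreb aminolysis of the lactone by the magnesium amide made in the flask opens the ring at the acyl C7–O bond, so C7 becomes the N-methoxy-N-methylamide and the C7' hydroxyl is set free with its configuration unchanged.

Step 7
Reactants: 12 hydroxy Weinreb amide; 13 chloromethyl phenyl selenide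
Product: 14 (3S,4R)-N-methoxy-N-methyl-4-ArP-3-[(THP-oxy)methyl]-4-[(phenylselanyl)methoxy]butanamide
Conditions: NaH, Bu4NI (cat.), THF, 0 °C → rt
Reagents that add atoms: none
Why: Williamson etherification, in which the C7' alkoxide displaces halide from the α-seleno halide 13 (iodide exchange speeds the SN2 step), the C9' oxygen being blocked as an acetal and the amide being a poor acceptor for the alkoxide because it would have to expel an amide anion, so that no stereocentre is touched.

Step 8
Reactants: 15 4-bromo-2-methoxyphenol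
Product: 16 (4-bromo-2-methoxyphenoxy)(tert-butyl)dimethylsilane
Conditions: TBSCl, imidazole, DMF, rt
Reagents that add atoms: tert-butyldimethylsilyl chloride, CC(C)(C)[Si](C)(C)Cl
Why: Silylation of the phenol (nucleophilic substitution at silicon) gives an aryl silyl ether that tolerates magnesium insertion and the later radical step and is removed by fluoride at the end.

Step 9
Reactants: 16 silylated aryl bromide; 14 selenomethyl ether amide
Product: 18 (3S,4R)-1-ArG-4-ArP-3-[(THP-oxy)methyl]-4-[(phenylselanyl)methoxy]butan-1-one, via aryl Grignard reagent 17 (not isolated)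
Conditions: Mg, I2 (cat.), THF, 50 °C; then 14, THF, 0 °C → rt; aq NH4Cl
Reagents that add atoms: none
Why: Weinreb ketone synthesis, in which the aryl Grignard reagent 17 adds only once because the magnesium-chelated tetrahedral adduct survives until work-up, a Grignard reagent being preferred to an aryllithium so that no selenium–metal exchange occurs at the O,Se-acetal.

Step 10
Reactants: 18 aryl ketone
Product: 21 (3S)-5-ArG-3-[(R)-ArP{(phenylselanyl)methoxy}methyl]-2,3-dihydrofuran, via hydroxy ketone 19 (not isolated), via cyclic hemiketal 20 (not isolated)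
Conditions: AcOH–THF–H2O (4:2:1), 45 °C; concentrate from toluene; then PPTS (cat.), 4 Å MS, toluene, 80 °C; Et3N
Reagents that add atoms: none
Why: Acid-catalysed acetal hydrolysis frees the C9' hydroxyl (19), which adds to the C7 ketone to give the five-membered hemiketal 20, and acid-catalysed dehydration with removal of water on molecular sieves (cyclodehydration of a γ-hydroxy ketone) should give the aryl enol ether of ring A without touching C8' or C7'.

Step 11
Reactants: 21 selenomethyl ether of the 5-aryl-2,3-dihydrofuran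
Product: 22 TBS ether of the target, tert-butyl{2-methoxy-4-[(1S,3aS,4R,6aS)-4-ArP-tetrahydro-1H,3H-furo[3,4-c]furan-1-yl]phenoxy}dimethylsilane
Conditions: Bu3SnH (syringe pump), AIBN (cat.), toluene (0.01 M), 80 °C
Reagents that add atoms: none
Why: The tributyltin radical abstracts the phenylselanyl group of 21 to give the nucleophilic O–CH2 radical at C9, which adds to C8, the β-carbon of the styrene-like aryl enol ether, and the resulting C7 radical, benzylic and oxygen-substituted, takes a hydrogen atom from Bu3SnH and carries the chain. The closest known reaction type is the stannane-mediated 5-exo cyclisation of α-alkoxymethyl radicals, generated from phenylselanylmethyl ethers, onto alkenes. Ring B (C7'–O–C9–C8–C8') closes in the 5-exo-trig mode and, because its three-atom tether starts at C8', it can only be fused cis to ring A, so C8 (S) is controlled by the existing C8' centre. C7 (S) is controlled by the shape of the new cis-fused bicycle: the stannane reaches the planar C7 radical on the convex face, anti to the C8–C9 bond, which leaves the guaiacyl ring on the concave (endo) side. The step needs ring closure to win over direct reduction of the C9 radical and 5-exo attack to win over 6-endo attack at C7; slow stannane addition at high dilution secures the first, and the substrate secures the second because only attack at C8 gives the stabilised C7 radical through a five-membered transition state. The prenyl alkene is too remote from C9 to compete, and C7' and C8' are already fixed by the aldol.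

Step 12
Reactants: 22 TBS ether of the target
Product: 23 target, 4-[(1S,3aS,4R,6aS)-4-ArP-tetrahydro-1H,3H-furo[3,4-c]furan-1-yl]-2-methoxyphenol
Conditions: Bu4NF, AcOH, THF, 0 °C
Reagents that add atoms: none
Why: Fluoride-mediated cleavage of the aryl silyl ether (desilylation driven by the Si–F bond), buffered with acetic acid so that neither phenoxide nor acid can epimerise the endo benzylic ether at C7, should free the guaiacyl phenol and leave the prenyl ether intact.

Compound list
1 | vanillin (4-hydroxy-3-methoxybenzaldehyde) | COc1cc(C=O)ccc1O | starting material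
2 | prenyl bromide (1-bromo-3-methylbut-2-ene) | CC(C)=CCBr | starting material
3 | O-prenylvanillin, 3-methoxy-4-(prenyloxy)benzaldehyde | COc1cc(C=O)ccc1OCC=C(C)C | intermediate
4 | (R)-4-benzyl-1,3-oxazolidin-2-one | O=C1N[C@H](Cc2ccccc2)CO1 | starting material
5 | methyl 4-chloro-4-oxobutanoate | COC(=O)CCC(Cl)=O | starting material
6 | methyl 4-[(4R)-4-benzyl-2-oxo-1,3-oxazolidin-3-yl]-4-oxobutanoate | COC(=O)CCC(=O)N1[C@H](Cc2ccccc2)COC1=O | intermediate
7 | dibutylboron Z-enolate of 6, methyl (3Z)-4-[(4R)-4-benzyl-2-oxo-1,3-oxazolidin-3-yl]-4-[(dibutylboranyl)oxy]but-3-enoate | COC(=O)C/C=C(\OB(CCCC)CCCC)N1[C@H](Cc2ccccc2)COC1=O | intermediate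
8 | syn-aldol adduct, methyl (3R,4R)-3-{[(4R)-4-benzyl-2-oxo-1,3-oxazolidin-3-yl]carbonyl}-4-hydroxy-4-ArP-butanoate | COC(=O)C[C@H]([C@@H](O)c1ccc(OCC=C(C)C)c(OC)c1)C(=O)N1[C@H](Cc2ccccc2)COC1=O | intermediate
9 | trans lactone imide, (4R)-4-benzyl-3-{[(2R,3R)-2-ArP-5-oxooxolan-3-yl]carbonyl}-1,3-oxazolidin-2-one | O=C1C[C@@H](C(=O)N2[C@H](Cc3ccccc3)COC2=O)[C@H](c2ccc(OCC=C(C)C)c(OC)c2)O1 | intermediate
10 | (4S,5R)-4-(hydroxymethyl)-5-ArP-oxolan-2-one | O=C1C[C@@H](CO)[C@H](c2ccc(OCC=C(C)C)c(OC)c2)O1 | intermediate
11 | (4S,5R)-5-ArP-4-[(THP-oxy)methyl]oxolan-2-one, both epimers at the acetal carbon | O=C1C[C@@H](COC2CCCCO2)[C@H](c2ccc(OCC=C(C)C)c(OC)c2)O1 | intermediate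
12 | (3S,4R)-4-hydroxy-N-methoxy-N-methyl-4-ArP-3-[(THP-oxy)methyl]butanamide | CON(C)C(=O)C[C@@H](COC1CCCCO1)[C@@H](O)c1ccc(OCC=C(C)C)c(OC)c1 | intermediate
13 | chloromethyl phenyl selenide | ClC[Se]c1ccccc1 | starting material
14 | (3S,4R)-N-methoxy-N-methyl-4-ArP-3-[(THP-oxy)methyl]-4-[(phenylselanyl)methoxy]butanamide | CON(C)C(=O)C[C@@H](COC1CCCCO1)[C@@H](OC[Se]c1ccccc1)c1ccc(OCC=C(C)C)c(OC)c1 | intermediate
15 | 4-bromo-2-methoxyphenol | COc1cc(Br)ccc1O | starting material
16 | (4-bromo-2-methoxyphenoxy)(tert-butyl)dimethylsilane | COc1cc(Br)ccc1O[Si](C)(C)C(C)(C)C | intermediate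
17 | {4-[(tert-butyldimethylsilyl)oxy]-3-methoxyphenyl}magnesium bromide | COc1cc([Mg]Br)ccc1O[Si](C)(C)C(C)(C)C | intermediate
18 | (3S,4R)-1-ArG-4-ArP-3-[(THP-oxy)methyl]-4-[(phenylselanyl)methoxy]butan-1-one | CC(C)(C)[Si](C)(C)Oc1ccc(cc1OC)C(=O)C[C@@H](COC1CCCCO1)[C@@H](OC[Se]c1ccccc1)c1ccc(OCC=C(C)C)c(OC)c1 | intermediate
19 | (3S,4R)-1-ArG-3-(hydroxymethyl)-4-ArP-4-[(phenylselanyl)methoxy]butan-1-one | CC(C)(C)[Si](C)(C)Oc1ccc(cc1OC)C(=O)C[C@@H](CO)[C@@H](OC[Se]c1ccccc1)c1ccc(OCC=C(C)C)c(OC)c1 | intermediate
20 | (4S)-2-ArG-4-[(R)-ArP{(phenylselanyl)methoxy}methyl]oxolan-2-ol, both anomers | CC(C)(C)[Si](C)(C)Oc1ccc(cc1OC)C2(O)C[C@@H](CO2)[C@@H](OC[Se]c3ccccc3)c3ccc(OCC=C(C)C)c(OC)c3 | intermediate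
21 | (3S)-5-ArG-3-[(R)-ArP{(phenylselanyl)methoxy}methyl]-2,3-dihydrofuran | CC(C)(C)[Si](C)(C)Oc1ccc(cc1OC)C2=C[C@@H](CO2)[C@@H](OC[Se]c3ccccc3)c3ccc(OCC=C(C)C)c(OC)c3 | intermediate
22 | tert-butyl{2-methoxy-4-[(1S,3aS,4R,6aS)-4-ArP-tetrahydro-1H,3H-furo[3,4-c]furan-1-yl]phenoxy}dimethylsilane | CC(C)(C)[Si](C)(C)Oc1ccc(cc1OC)[C@H]2OC[C@@H]3[C@H]2CO[C@H]3c1ccc(OCC=C(C)C)c(OC)c1 | intermediate
23 | 4-[(1S,3aS,4R,6aS)-4-ArP-tetrahydro-1H,3H-furo[3,4-c]furan-1-yl]-2-methoxyphenol | COc1cc([C@H]2OC[C@@H]3[C@H]2CO[C@H]3c2ccc(OCC=C(C)C)c(OC)c2)ccc1O | target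

Total step count: 12. Longest linear sequence: 10 steps (steps 1, 3, 4, 5, 6, 7, 9, 10, 11, 12).

Steps most likely to fail

Step 11. The C9 radical may be reduced by the stannane before it closes, since a nucleophilic radical meets an electron-rich alkene, or hydrogen delivery at C7 may be poorly face-selective. The fallback makes the same bond by an ionic route that sets out from 21 and makes no new compound (F0). Methyl triflate with 2,6-di-tert-butyl-4-methylpyridine in CH2Cl2 at −78 °C alkylates selenium and releases the oxocarbenium ion at C9. The enol ether carbon C8 attacks it in a polarity-matched Prins-type 5-exo closure. Et3SiH present in the flask then reduces the aryl-stabilised oxocarbenium ion at C7 from the convex face, and the sequence comes back to the route at 22.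

Step 10. Acid may ionise the electron-rich benzylic C7'–O bond, or the enol ether may be hydrated or dimerised during the dehydration. The fallback builds ring A without dehydrating a hemiketal and sets out from 14. AcOH–THF–H2O removes the THP group to give the hydroxy amide F1, which lactonises on gentle warming with PPTS in toluene to the ring A lactone F2. KN(SiMe3)2 and (PhO)2P(O)Cl in THF at −78 °C convert it into the ketene acetal phosphate F3. Negishi coupling with the arylzinc chloride F4, made from Grignard reagent 17 and ZnCl2, under Pd(PPh3)4 catalysis in THF joins C7 to the aryl ring and comes back to the route at 21.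

Step 7. The C7' alkoxide may close back onto the amide with loss of the amine, or may alkylate too slowly at the hindered benzylic oxygen. The fallback assembles the ether without an alkoxide and sets out from 12. Dimethyl sulfide and dibenzoyl peroxide with 2,6-lutidine in MeCN at 0 °C give the methylthiomethyl ether F5. SO2Cl2 in CH2Cl2 at −78 °C converts it into the chloromethyl ether F6. PhSeH with iPr2NEt then displaces chloride and comes back to the route at 14.

Further compounds
F0 | step 11 | none | none
F1 | step 10 | (3S,4R)-3-(hydroxymethyl)-N-methoxy-N-methyl-4-ArP-4-[(phenylselanyl)methoxy]butanamide | CON(C)C(=O)C[C@@H](CO)[C@@H](OC[Se]c1ccccc1)c1ccc(OCC=C(C)C)c(OC)c1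
F2 | step 10 | (4S)-4-[(R)-ArP{(phenylselanyl)methoxy}methyl]oxolan-2-one | O=C1C[C@@H](CO1)[C@@H](OC[Se]c1ccccc1)c1ccc(OCC=C(C)C)c(OC)c1
F3 | step 10 | diphenyl (4S)-4-[(R)-ArP{(phenylselanyl)methoxy}methyl]-4,5-dihydrofuran-2-yl phosphate | O=P(Oc1ccccc1)(Oc1ccccc1)OC1=C[C@@H](CO1)[C@@H](OC[Se]c1ccccc1)c1ccc(OCC=C(C)C)c(OC)c1
F4 | step 10 | {4-[(tert-butyldimethylsilyl)oxy]-3-methoxyphenyl}zinc chloride | COc1cc([Zn]Cl)ccc1O[Si](C)(C)C(C)(C)C
F5 | step 7 | (3S,4R)-N-methoxy-N-methyl-4-ArP-4-[(methylsulfanyl)methoxy]-3-[(THP-oxy)methyl]butanamide | CON(C)C(=O)C[C@@H](COC1CCCCO1)[C@@H](OCSC)c1ccc(OCC=C(C)C)c(OC)c1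
F6 | step 7 | (3S,4R)-4-(chloromethoxy)-N-methoxy-N-methyl-4-ArP-3-[(THP-oxy)methyl]butanamide | CON(C)C(=O)C[C@@H](COC1CCCCO1)[C@@H](OCCl)c1ccc(OCC=C(C)C)c(OC)c1
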